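**Retrosynthetic overview**

1. Target ⇒ desilylation and outer-face epoxidation of the 1(10)E alkene of a heliangolide lactone; the exocyclic methylene comes from a Mannich/elimination on the saturated lactone.
2. Lactone and C8 ester ⇒ one Evans–Tishchenko reduction of a C8-hydroxy C6-ketone with the epoxy aldehyde (sets C6 and installs the ester), then lactonisation of the C7 acetamide arm.
3. Ten-membered ring ⇒ anionic oxy-Cope ring expansion of a trans-1,2-dialkenylcyclohexenol (gives 1(10)E, keeps 4Z, sets C8); the enolate is alkylated at C7 in the same flask.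
4. Cyclohexenone ⇒ 4-methoxy-2-methylphenol, by oxidative dearomatisation to the quinone monoketal and catalytic enantioselective isopropenyl 1,4-addition in one flask; every later ring stereocentre is relayed from this one.
5. Ring order: six-membered carbocycle (from the arene) → ten-membered carbocycle → γ-lactone → ring epoxide. The side-chain epoxide comes from a Sharpless epoxidation of tiglyl alcohol.

Assumption: the target is read as (1R,3S,6R,7R,8R,10R), 4Z, with a (2R,3S) tiglate-derived epoxy ester; germacrane numbering (C1–C10 ring, C11–C13 lactone arm, C14/C15 methyls) is used for ring positions in all intermediates, and the six starting materials are bought.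

**Route**

Step 1
Reactants: 1 4-methoxy-2-methylphenol; 2 isopropenylboronic acid pinacol ester
Product: 4 (5S)-4,4-dimethoxy-2-methyl-5-(prop-1-en-2-yl)cyclohex-2-en-1-one, via quinone monoketal 3 (not isolated)
Conditions: PhI(OAc)2 (1.0 equiv), MeOH, 0 °C; evaporate; then 2 (1.5 equiv), [Rh(OH)(cod)]2 (2.5 mol %), (S)-BINAP (6 mol %), KOH, dioxane/H2O 10:1, 40 °C
Reagents that add atoms: methanol CO
Why: Hypervalent-iodine oxidative dearomatisation gives the achiral cross-conjugated dienone, and a Hayashi–Miyaura rhodium-catalysed asymmetric 1,4-addition then alkenylates only the enone arm without the α-methyl group, the (S)-BINAP complex selecting the face that gives 5S (the sense that gives (S)-3-substituted cyclohexanones from cyclohexenone).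

Step 2
Reactants: 4 (5S)-4,4-dimethoxy-2-methyl-5-(prop-1-en-2-yl)cyclohex-2-en-1-one
Product: 6 (4S,6S)-4-hydroxy-3-methyl-6-(prop-1-en-2-yl)cyclohex-2-en-1-one, via ketal alcohol 5 (not isolated)
Conditions: NaBH4, CeCl3·7H2O, MeOH, −78 °C; then 1 M HCl, THF, 0 °C
Reagents that add atoms: water O
Why: Luche 1,2-reduction delivers hydride axially to the half-chair with the isopropenyl group equatorial, giving the cis (1S,5S) alcohol as carvone gives cis-carveol, and mild-acid ketal hydrolysis then unveils the transposed enone.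

Step 3
Reactants: 6 (4S,6S)-4-hydroxy-3-methyl-6-(prop-1-en-2-yl)cyclohex-2-en-1-one
Product: 7 (4S,6S)-4-[(tert-butyldimethylsilyl)oxy]-3-methyl-6-(prop-1-en-2-yl)cyclohex-2-en-1-one
Conditions: TBSCl, imidazole, DMF, 0 °C → rt
Reagents that add atoms: tert-butyldimethylsilyl chloride CC(C)(C)[Si](C)(C)Cl
Why: Standard silyl ether formation protects the C3 oxygen with a group that survives KH, organolithium and DDQ and is removed last.

Step 4
Reactants: 8 4-methoxybenzyl alcohol; 9 ethyl vinyl ether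
Product: 10 4-methoxybenzyl vinyl ether
Conditions: Pd(OAc)2 (1 mol %), 1,10-phenanthroline (1 mol %), 9 as solvent, 40 °C
Reagents that add atoms: none
Why: Palladium-catalysed transfer vinylation (transetherification) is driven by the large excess of ethyl vinyl ether.

Step 5
Reactants: 10 4-methoxybenzyl vinyl ether
Product: 12 (Z)-2-bromoethenyl 4-methoxybenzyl ether, via dibromide 11 (not isolated)
Conditions: Br2, CH2Cl2, −78 °C; then iPr2NEt, 0 → 40 °C
Reagents that add atoms: bromine BrBr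
Why: Electrophilic bromine addition to the enol ether followed by amine-promoted dehydrobromination through the α-bromo ether gives mainly the Z-2-bromovinyl ether (cis preference of 1-halo-2-alkoxyethenes), the minor E isomer being removed by chromatography.

Step 6
Reactants: 7 (4S,6S)-4-[(tert-butyldimethylsilyl)oxy]-3-methyl-6-(prop-1-en-2-yl)cyclohex-2-en-1-one; 12 (Z)-2-bromoethenyl 4-methoxybenzyl ether
Product: 14 (1S,4S,6S)-4-[(tert-butyldimethylsilyl)oxy]-1-{(Z)-2-[(4-methoxybenzyl)oxy]ethenyl}-3-methyl-6-(prop-1-en-2-yl)cyclohex-2-en-1-ol, via alkenyllithium 13 (not isolated)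
Conditions: 12, t-BuLi (2.0 equiv), Et2O, −78 °C; then 7, THF, −78 °C; NH4Cl aq
Reagents that add atoms: none
Why: Bromine–lithium exchange with retention gives the configurationally stable cis-2-alkoxyvinyllithium, whose 1,2-addition occurs on the carbonyl face opposite the adjacent equatorial isopropenyl group (as vinyl organometallics do with isopiperitenone), setting the carbinol centre S with the two alkenyl groups trans.

Step 7
Reactants: 14 (1S,4S,6S)-4-[(tert-butyldimethylsilyl)oxy]-1-{(Z)-2-[(4-methoxybenzyl)oxy]ethenyl}-3-methyl-6-(prop-1-en-2-yl)cyclohex-2-en-1-ol; 15 2-bromo-N-methoxy-N-methylacetamide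
Product: 17 2-[(1R,2R,4E,7S,8Z)-7-[(tert-butyldimethylsilyl)oxy]-2-[(4-methoxybenzyl)oxy]-4,8-dimethyl-10-oxocyclodeca-4,8-dien-1-yl]-N-methoxy-N-methylacetamide, via potassium enolate 16 (not isolated)
Conditions: KH, 18-crown-6, THF, −20 → 0 °C; then −78 °C, 15; NH4Cl aq at −78 °C
Reagents that add atoms: none
Why: Anionic oxy-Cope [3,3] rearrangement through the chair transition state with both ring bonds equatorial expands the ring to the ten-membered enolate, creating the 1(10)E alkene, keeping the 4Z alkene of the old ring and transferring chirality to C8 (the cis alkoxy group sits axial, hence 8R); the enolate is then alkylated by SN2 on its outer face in the parallel-alkene conformer delivered by the rearrangement, which places the side chain β (7R).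

Step 8
Reactants: 17 2-[(1R,2R,4E,7S,8Z)-7-[(tert-butyldimethylsilyl)oxy]-2-[(4-methoxybenzyl)oxy]-4,8-dimethyl-10-oxocyclodeca-4,8-dien-1-yl]-N-methoxy-N-methylacetamide
Product: 18 2-[(1R,2R,4E,7S,8Z)-7-[(tert-butyldimethylsilyl)oxy]-2-hydroxy-4,8-dimethyl-10-oxocyclodeca-4,8-dien-1-yl]-N-methoxy-N-methylacetamide
Conditions: DDQ, CH2Cl2/pH 7 buffer, 0 °C
Reagents that add atoms: none
Why: Oxidative PMB ether cleavage by DDQ frees the C8 hydroxyl under buffered neutral conditions, and the Weinreb amide is too poor an acylating agent to lactonise onto it.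

Step 9
Reactants: 19 (E)-2-methylbut-2-en-1-ol
Product: 20 [(2S,3S)-2,3-dimethyloxiran-2-yl]methanol
Conditions: Ti(OiPr)4 (5 mol %), L-(+)-diethyl tartrate (6 mol %), t-BuOOH, 4 Å MS, CH2Cl2, −20 °C
Reagents that add atoms: tert-butyl hydroperoxide CC(C)(C)OO
Why: Sharpless asymmetric epoxidation with L-(+)-diethyl tartrate delivers oxygen to the face that gives (2S,3S) epoxy alcohols from E-allylic alcohols, and the E geometry fixes the two methyl groups cis.

Step 10
Reactants: 20 [(2S,3S)-2,3-dimethyloxiran-2-yl]methanol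
Product: 21 (2R,3S)-2,3-dimethyloxirane-2-carbaldehyde
Conditions: TEMPO (10 mol %), PhI(OAc)2, CH2Cl2, rt
Reagents that add atoms: none
Why: TEMPO-catalysed alcohol oxidation stops at the non-enolisable epoxy aldehyde without touching the epoxide; C2 becomes R only through the change in substituent priority.

Step 11
Reactants: 18 2-[(1R,2R,4E,7S,8Z)-7-[(tert-butyldimethylsilyl)oxy]-2-hydroxy-4,8-dimethyl-10-oxocyclodeca-4,8-dien-1-yl]-N-methoxy-N-methylacetamide; 21 (2R,3S)-2,3-dimethyloxirane-2-carbaldehyde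
Product: 23 (3aR,4R,6E,9S,10Z,11aR)-9-[(tert-butyldimethylsilyl)oxy]-6,10-dimethyl-2-oxo-2,3,3a,4,5,8,9,11a-octahydrocyclodeca[b]furan-4-yl (2R,3S)-2,3-dimethyloxirane-2-carboxylate, via hydroxy amide ester 22 (not isolated)
Conditions: SmI2 (30 mol %), 21 (4 equiv), THF, −10 °C; then PPTS, toluene, 50 °C
Reagents that add atoms: none
Why: Evans–Tishchenko reduction: the C8 hydroxyl forms a samarium-bound hemiacetal with 21 and passes its hydride intramolecularly to the C6 ketone on the face syn to O8 (six-membered chair transition state), giving the 1,3-anti 6α alcohol (6R) while O8 emerges acylated as the required epoxy ester; mild acid then closes the trans-fused γ-lactone from O6 onto the Weinreb amide (lactonisation).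

Step 12
Reactants: 23 (3aR,4R,6E,9S,10Z,11aR)-9-[(tert-butyldimethylsilyl)oxy]-6,10-dimethyl-2-oxo-2,3,3a,4,5,8,9,11a-octahydrocyclodeca[b]furan-4-yl (2R,3S)-2,3-dimethyloxirane-2-carboxylate
Product: 26 (3aR,4R,6E,9S,10Z,11aR)-9-[(tert-butyldimethylsilyl)oxy]-6,10-dimethyl-3-methylidene-2-oxo-2,3,3a,4,5,8,9,11a-octahydrocyclodeca[b]furan-4-yl (2R,3S)-2,3-dimethyloxirane-2-carboxylate, via Mannich base 24 (not isolated), via ammonium iodide 25 (not isolated)
Conditions: LiN(iPr)2, THF, −78 °C; CH2=NMe2+ I−, −78 → 0 °C; then MeI, MeOH, rt; then NaHCO3 aq, CH2Cl2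
Reagents that add atoms: Eschenmoser's salt C=[N+](C)C.[I-]
Why: α-Methylenation by the Eschenmoser Mannich sequence: the lithium lactone enolate is aminomethylated, the amine is quaternised and E1cB elimination gives the exocyclic alkene, while the C8 ester has no α-hydrogen and survives the base.

Step 13
Reactants: 26 (3aR,4R,6E,9S,10Z,11aR)-9-[(tert-butyldimethylsilyl)oxy]-6,10-dimethyl-3-methylidene-2-oxo-2,3,3a,4,5,8,9,11a-octahydrocyclodeca[b]furan-4-yl (2R,3S)-2,3-dimethyloxirane-2-carboxylate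
Product: 27 (1R,3S,6R,7R,8R,10R)-3-[(tert-butyldimethylsilyl)oxy]-1,10-epoxy-8-{[(2R,3S)-2,3-dimethyloxiran-2-yl]carbonyloxy}germacra-4Z,11(13)-dien-12,6-olide
Conditions: mCPBA (1.05 equiv), NaHCO3, CH2Cl2, 0 °C
Reagents that add atoms: 3-chloroperbenzoic acid OOC(=O)c1cccc(Cl)c1
Why: Prilezhaev epoxidation: the strained, electron-rich 1(10)E alkene reacts much faster than the 4Z alkene (flanked by two allylic C–O bonds), the α-methylene lactone or the ester, and the peracid attacks its outer face in the lactone-locked conformer, giving the 1β,10α epoxide (1R,10R) found in natural heliangolide epoxides.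

Step 14
Reactants: 27 (1R,3S,6R,7R,8R,10R)-3-[(tert-butyldimethylsilyl)oxy]-1,10-epoxy-8-{[(2R,3S)-2,3-dimethyloxiran-2-yl]carbonyloxy}germacra-4Z,11(13)-dien-12,6-olide
Product: 28 (1R,3S,6R,7R,8R,10R)-1,10-epoxy-3-hydroxy-8-{[(2R,3S)-2,3-dimethyloxiran-2-yl]carbonyloxy}germacra-4Z,11(13)-dien-12,6-olide (CNP0268255.6)
Conditions: HF·pyridine, pyridine, THF, 0 °C
Reagents that add atoms: none
Why: Fluoride-mediated silyl ether cleavage with pyridine-buffered HF·pyridine removes the allylic TBS group without opening either epoxide or touching the α-methylene lactone.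

**Compound list**

1 | 4-methoxy-2-methylphenol | COc1ccc(O)c(C)c1 | starting material
2 | isopropenylboronic acid pinacol ester | CC(=C)B1OC(C)(C)C(C)(C)O1 | starting material
3 | 4,4-dimethoxy-2-methylcyclohexa-2,5-dien-1-one | COC1(OC)C=CC(=O)C(C)=C1 | intermediate
4 | (5S)-4,4-dimethoxy-2-methyl-5-(prop-1-en-2-yl)cyclohex-2-en-1-one | O=C1C(C)=CC(OC)(OC)[C@H](C(C)=C)C1 | intermediate
5 | (1S,5S)-4,4-dimethoxy-2-methyl-5-(prop-1-en-2-yl)cyclohex-2-en-1-ol (cis) | O[C@@H]1C(C)=CC(OC)(OC)[C@H](C(C)=C)C1 | intermediate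
6 | (4S,6S)-4-hydroxy-3-methyl-6-(prop-1-en-2-yl)cyclohex-2-en-1-one (cis) | O=C1C=C(C)[C@@H](O)C[C@H]1C(C)=C | intermediate
7 | (4S,6S)-4-[(tert-butyldimethylsilyl)oxy]-3-methyl-6-(prop-1-en-2-yl)cyclohex-2-en-1-one | O=C1C=C(C)[C@@H](O[Si](C)(C)C(C)(C)C)C[C@H]1C(C)=C | intermediate
8 | 4-methoxybenzyl alcohol | COc1ccc(CO)cc1 | starting material
9 | ethyl vinyl ether | CCOC=C | starting material
10 | 4-methoxybenzyl vinyl ether | COc1ccc(COC=C)cc1 | intermediate
11 | 1-[(1,2-dibromoethoxy)methyl]-4-methoxybenzene | COc1ccc(COC(Br)CBr)cc1 | intermediate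
12 | (Z)-2-bromoethenyl 4-methoxybenzyl ether | COc1ccc(CO/C=C\Br)cc1 | intermediate
13 | (Z)-2-[(4-methoxybenzyl)oxy]ethenyllithium | COc1ccc(CO/C=C\[Li])cc1 | intermediate
14 | (1S,4S,6S)-4-[(tert-butyldimethylsilyl)oxy]-1-{(Z)-2-[(4-methoxybenzyl)oxy]ethenyl}-3-methyl-6-(prop-1-en-2-yl)cyclohex-2-en-1-ol | COc1ccc(CO/C=C\[C@]2(O)C=C(C)[C@@H](O[Si](C)(C)C(C)(C)C)C[C@H]2C(C)=C)cc1 | intermediate
15 | 2-bromo-N-methoxy-N-methylacetamide | CON(C)C(=O)CBr | starting material
16 | potassium (1Z,3R,5E,8S,9Z)-8-[(tert-butyldimethylsilyl)oxy]-3-[(4-methoxybenzyl)oxy]-5,9-dimethylcyclodeca-1,5,9-trien-1-olate | [K+].[O-]/C1=C\[C@H](OCc2ccc(OC)cc2)C/C(C)=C/C[C@H](O[Si](C)(C)C(C)(C)C)/C(C)=C\1 | intermediate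
17 | 2-[(1R,2R,4E,7S,8Z)-7-[(tert-butyldimethylsilyl)oxy]-2-[(4-methoxybenzyl)oxy]-4,8-dimethyl-10-oxocyclodeca-4,8-dien-1-yl]-N-methoxy-N-methylacetamide | O=C1/C=C(/C)[C@@H](O[Si](C)(C)C(C)(C)C)C/C=C(C)/C[C@@H](OCc2ccc(OC)cc2)[C@H]1CC(=O)N(C)OC | intermediate
18 | 2-[(1R,2R,4E,7S,8Z)-7-[(tert-butyldimethylsilyl)oxy]-2-hydroxy-4,8-dimethyl-10-oxocyclodeca-4,8-dien-1-yl]-N-methoxy-N-methylacetamide | O=C1/C=C(/C)[C@@H](O[Si](C)(C)C(C)(C)C)C/C=C(C)/C[C@@H](O)[C@H]1CC(=O)N(C)OC | intermediate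
19 | (E)-2-methylbut-2-en-1-ol | C/C=C(\C)CO | starting material
20 | [(2S,3S)-2,3-dimethyloxiran-2-yl]methanol | OC[C@]1(C)O[C@H]1C | intermediate
21 | (2R,3S)-2,3-dimethyloxirane-2-carbaldehyde | O=C[C@]1(C)O[C@H]1C | intermediate
22 | (1R,2S,3R,4Z,6S,8E)-6-[(tert-butyldimethylsilyl)oxy]-3-hydroxy-2-{2-[methoxy(methyl)amino]-2-oxoethyl}-5,9-dimethylcyclodeca-4,8-dien-1-yl (2R,3S)-2,3-dimethyloxirane-2-carboxylate | O[C@@H]1/C=C(/C)[C@@H](O[Si](C)(C)C(C)(C)C)C/C=C(C)/C[C@@H](OC(=O)[C@]2(C)O[C@H]2C)[C@H]1CC(=O)N(C)OC | intermediate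
23 | (3aR,4R,6E,9S,10Z,11aR)-9-[(tert-butyldimethylsilyl)oxy]-6,10-dimethyl-2-oxo-2,3,3a,4,5,8,9,11a-octahydrocyclodeca[b]furan-4-yl (2R,3S)-2,3-dimethyloxirane-2-carboxylate | C1C(=O)O[C@@H]2/C=C(/C)[C@@H](O[Si](C)(C)C(C)(C)C)C/C=C(C)/C[C@@H](OC(=O)[C@]3(C)O[C@H]3C)[C@@H]12 | intermediate
24 | 3-[(dimethylamino)methyl] derivative of 23 (C3 epimers) | CN(C)CC1C(=O)O[C@@H]2/C=C(/C)[C@@H](O[Si](C)(C)C(C)(C)C)C/C=C(C)/C[C@@H](OC(=O)[C@]3(C)O[C@H]3C)[C@@H]12 | intermediate
25 | 3-[(trimethylammonio)methyl] derivative of 23, iodide | C[N+](C)(C)CC1C(=O)O[C@@H]2/C=C(/C)[C@@H](O[Si](C)(C)C(C)(C)C)C/C=C(C)/C[C@@H](OC(=O)[C@]3(C)O[C@H]3C)[C@@H]12.[I-] | intermediate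
26 | (3aR,4R,6E,9S,10Z,11aR)-9-[(tert-butyldimethylsilyl)oxy]-6,10-dimethyl-3-methylidene-2-oxo-2,3,3a,4,5,8,9,11a-octahydrocyclodeca[b]furan-4-yl (2R,3S)-2,3-dimethyloxirane-2-carboxylate | C=C1C(=O)O[C@@H]2/C=C(/C)[C@@H](O[Si](C)(C)C(C)(C)C)C/C=C(C)/C[C@@H](OC(=O)[C@]3(C)O[C@H]3C)[C@@H]12 | intermediate
27 | (1R,3S,6R,7R,8R,10R)-3-[(tert-butyldimethylsilyl)oxy]-1,10-epoxy-8-{[(2R,3S)-2,3-dimethyloxiran-2-yl]carbonyloxy}germacra-4Z,11(13)-dien-12,6-olide | C=C1C(=O)O[C@@H]2/C=C(/C)[C@@H](O[Si](C)(C)C(C)(C)C)C[C@H]3O[C@]3(C)C[C@@H](OC(=O)[C@]3(C)O[C@H]3C)[C@@H]12 | intermediate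
28 | (1R,3S,6R,7R,8R,10R)-1,10-epoxy-3-hydroxy-8-{[(2R,3S)-2,3-dimethyloxiran-2-yl]carbonyloxy}germacra-4Z,11(13)-dien-12,6-olide (3β-OH, H-6β, H-7α, 8β-ester, 1β,10α-epoxide) | C=C1C(=O)O[C@@H]2/C=C(/C)[C@@H](O)C[C@H]3O[C@]3(C)C[C@@H](OC(=O)[C@]3(C)O[C@H]3C)[C@@H]12 | target

**Step count and risk**

Total step count: 14. Longest linear sequence: 10 steps (steps 1, 2, 3, 6, 7, 8, 11, 12, 13, 14).

The three steps most likely to fail:

Step 7. The potassium enolate carries a β-alkoxy leaving group (E1cB loss of the C8 oxygen), and the C7 configuration rests on outer-face alkylation of one conformer. The fallback sets out from 14 and avoids a free enolate during ring expansion. Compound 14 is silylated with N-(trimethylsilyl)imidazole to the (1S,4S,6S)-1-(trimethylsilyloxy) ether of 14 F4. F4 is rearranged thermally (neutral silyloxy-Cope, toluene, 200 °C, sealed tube) to {[(1Z,3R,5E,8S,9Z)-8-[(tert-butyldimethylsilyl)oxy]-3-[(4-methoxybenzyl)oxy]-5,9-dimethylcyclodeca-1,5,9-trien-1-yl]oxy}trimethylsilane F5. F5 is cleaved with CH3Li in THF at −78 °C to the lithium (1Z,3R,5E,8S,9Z)-cyclodecatrienolate F6, which is less prone to elimination than the crown-complexed potassium enolate. F6 is alkylated with 15 in THF/DMPU, and the route is rejoined at 17.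

Step 11. The hindered epoxy aldehyde may be a poor hydride donor, and acyl migration or lactonisation onto O8 may compete. The fallback sets out from 18 and separates reduction from acylation. Compound 18 is reduced with Me4NBH(OAc)3 in AcOH/MeCN at −25 °C (hydroxyl-directed, 1,3-anti) to 2-[(1R,2R,4E,7S,8Z,10R)-7-[(tert-butyldimethylsilyl)oxy]-2,10-dihydroxy-4,8-dimethylcyclodeca-4,8-dien-1-yl]-N-methoxy-N-methylacetamide F7. PPTS in toluene closes F7 to (3aR,4R,6E,9S,10Z,11aR)-9-[(tert-butyldimethylsilyl)oxy]-4-hydroxy-6,10-dimethyl-3a,4,5,8,9,11a-hexahydrocyclodeca[b]furan-2(3H)-one F8; the trans-fused 12,6-lactone is the form in which 8β-hydroxy germacranolides are isolated. Aldehyde 21 is oxidised with NaClO2/NaH2PO4/2-methylbut-2-ene to (2R,3S)-2,3-dimethyloxirane-2-carboxylic acid F9. F8 is esterified with F9 (2,4,6-trichlorobenzoyl chloride, Et3N, DMAP, toluene), and the route is rejoined at 23.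

Step 1. Arm selectivity and enantioselectivity of the rhodium alkenylation on a γ,γ-dialkoxy dienone, run in the presence of the oxidation by-products, are not assured. The fallback sets out from 1 and obtains the enantiomer by enzymatic resolution instead of asymmetric catalysis. The oxidation is stopped at isolated 3. CH2=C(CH3)MgBr with CuBr·SMe2 (cat.) and TMSCl in THF at −78 °C gives racemic 4,4-dimethoxy-2-methyl-5-(prop-1-en-2-yl)cyclohex-2-en-1-one F1. Luche reduction gives racemic cis-4,4-dimethoxy-2-methyl-5-(prop-1-en-2-yl)cyclohex-2-en-1-ol F2. Amano lipase PS with vinyl acetate acetylates the fast (1R) enantiomer to (1R,5R)-4,4-dimethoxy-2-methyl-5-(prop-1-en-2-yl)cyclohex-2-en-1-yl acetate F3 and leaves the (1S,5S) alcohol, so the route is rejoined at 5 (then the acid hydrolysis of step 2).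

**Further compounds**

F1 | step 1 | racemic 4,4-dimethoxy-2-methyl-5-(prop-1-en-2-yl)cyclohex-2-en-1-one | O=C1C(C)=CC(OC)(OC)C(C(C)=C)C1
F2 | step 1 | racemic cis-4,4-dimethoxy-2-methyl-5-(prop-1-en-2-yl)cyclohex-2-en-1-ol | O[C@@H]1C(C)=CC(OC)(OC)[C@H](C(C)=C)C1.O[C@H]1C(C)=CC(OC)(OC)[C@@H](C(C)=C)C1
F3 | step 1 | (1R,5R)-4,4-dimethoxy-2-methyl-5-(prop-1-en-2-yl)cyclohex-2-en-1-yl acetate | CC(=O)O[C@H]1C(C)=CC(OC)(OC)[C@@H](C(C)=C)C1
F4 | step 7 | (1S,4S,6S)-1-(trimethylsilyloxy) ether of 14 | COc1ccc(CO/C=C\[C@]2(O[Si](C)(C)C)C=C(C)[C@@H](O[Si](C)(C)C(C)(C)C)C[C@H]2C(C)=C)cc1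
F5 | step 7 | {[(1Z,3R,5E,8S,9Z)-8-[(tert-butyldimethylsilyl)oxy]-3-[(4-methoxybenzyl)oxy]-5,9-dimethylcyclodeca-1,5,9-trien-1-yl]oxy}trimethylsilane | C[Si](C)(C)O/C1=C\[C@H](OCc2ccc(OC)cc2)C/C(C)=C/C[C@H](O[Si](C)(C)C(C)(C)C)/C(C)=C\1
F6 | step 7 | lithium (1Z,3R,5E,8S,9Z)-8-[(tert-butyldimethylsilyl)oxy]-3-[(4-methoxybenzyl)oxy]-5,9-dimethylcyclodeca-1,5,9-trien-1-olate | [Li+].[O-]/C1=C\[C@H](OCc2ccc(OC)cc2)C/C(C)=C/C[C@H](O[Si](C)(C)C(C)(C)C)/C(C)=C\1
F7 | step 11 | 2-[(1R,2R,4E,7S,8Z,10R)-7-[(tert-butyldimethylsilyl)oxy]-2,10-dihydroxy-4,8-dimethylcyclodeca-4,8-dien-1-yl]-N-methoxy-N-methylacetamide | O[C@@H]1/C=C(/C)[C@@H](O[Si](C)(C)C(C)(C)C)C/C=C(C)/C[C@@H](O)[C@H]1CC(=O)N(C)OC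
F8 | step 11 | (3aR,4R,6E,9S,10Z,11aR)-9-[(tert-butyldimethylsilyl)oxy]-4-hydroxy-6,10-dimethyl-3a,4,5,8,9,11a-hexahydrocyclodeca[b]furan-2(3H)-one | C1C(=O)O[C@@H]2/C=C(/C)[C@@H](O[Si](C)(C)C(C)(C)C)C/C=C(C)/C[C@@H](O)[C@@H]12
F9 | step 11 | (2R,3S)-2,3-dimethyloxirane-2-carboxylic acid | OC(=O)[C@]1(C)O[C@H]1C
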